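I counted what was missing.

| setting | Monday's | Tuesday's | Friday's | flask |
|---|---|---|---|---|
| substrate | 10 mM | 10 mM | 5 mM | 10 mM |
| first nucleophile | 10 mM | 40 mM | 20 mM | 20.0 mM |
| solid second nucleophile | 12 mM | 12 mM | 12 mM | 12.0 mM |
| remark | run made earlier | run made earlier | run made earlier |  |
| time |  |  |  | 15 d |

| run | time / d | target / % | other capture product / % |
|---|---|---|---|
| Monday's | 0.625 | 18.6 | 37.3 |
| Monday's | 1.67 | 17.6 | 46.9 |
| Monday's | 4.00 | 16.3 | 48.4 |
| Monday's | 10.0 | 17.1 | 47.7 |
| Tuesday's | 0.625 | 26.1 | 22.5 |
| Tuesday's | 1.67 | 23.9 | 28.8 |
| Tuesday's | 4.00 | 23.9 | 28.7 |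
| Tuesday's | 10.0 | 24.1 | 29.5 |
| Friday's | 2.50 | 18.2 | 44.1 |
| Friday's | 5.00 | 19.4 | 44.7 |
| Friday's | 6.00 | 18.9 | 44.0 |
| Friday's | 10.0 | 19.4 | 44.4 |

(standard deviation of a reading: 0.5 percentage points)

- the earlier runs were read with a standard deviation of 0.5 percentage points
- at the start none of the solid second nucleophile is in solution

- share of target in target plus other capture product at 10 min
- share of target in target plus other capture product at 8.0 h
- share of target in target plus other capture product at 15 d
- which of target and other capture product there is more of at 15 d

Late in each run the readings had stopped moving beyond their scatter of 0.5 percentage points, yet target and other capture product did not add up to the charge. At 10.0 d, I divided the unread part of the charge by the target: Monday's run gave 2.06, Tuesday's 1.93 and Friday's 1.87. I carried their mean, 1.95, as the shadow ratio, the unread part of the charge per part of target once the readings stand still.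

Next I took the selectivity, target per other capture product: 0.358 on Monday and 0.817 on Tuesday, with the same substrate charge as this flask. This flask's 20.0 mM of first nucleophile is the geometric mean of their charges, so I took the geometric mean of the ratios, 0.541. That put the share at 35.1%, with other capture product ahead. The charge must hold target, its shadow and other capture product, so the shadow ratio gave target 20.8% of the charge and other capture product 38.4%.

The weak link was the geometric mean. A straight line between the two runs gave 0.511, a share of 33.8%, and I kept my end share between these two values.

The forecast said “the share starts high and falls to a plateau”. It gave 85% at 10 min, 48% at 8.0 h and 34% at 15 d, within 31.5% to 37%, with other capture product ahead. My first end share stood 1.1 points above its figure.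

The flask gave 97.5% at 10 min, 57.8% at 8.0 h and 34.8% at 15 d, with other capture product ahead.

    substrate ⇌ intermediate (K = 0.0980, k = 0.00260 min⁻¹)
    first nucleophile + intermediate → target (k = 35.0 M⁻¹ min⁻¹)
    second nucleophile + intermediate → other capture product (k = 530 M⁻¹ min⁻¹)
    solid second nucleophile ⇌ second nucleophile, rate k4*(cs4 - [second nucleophile]) while solid is left; crystals form when [second nucleophile] > cs4 (solubility = 7.90 mM, k = 8.10 × 10⁻⁴ min⁻¹)
    target ⇌ isomer of the product (K = 2.00, k = 0.00320 min⁻¹)

The unread part of this flask was the isomer of the product, 41.0% of the charge at 15.0 d, beside 20.5% of target, and the shadow ratio times that target gives 40.0%. In the neighbour with 5.0 mM of first nucleophile, target stood at 13.7%, so the shadow ratio gives 26.7%, and that neighbour held 27.5% of isomer of the product.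

The numbers in the tables were computed from invented constants; noise was put on by code.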